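**Strategy.** The seven-membered ring of ampelopsin B is joined to the dihydrobenzofuran only by two aryl–C(sp3) bonds: C8 (the CH2 group) to C4 of ring A (the benzo ring of the benzofuran), and the unoxygenated carbon of resorcinol ring B to C3 of the dihydrofuran. Cutting both gives a 4-iodo-2-arylbenzofuran and an enantioenriched 2,2-diarylethyl boronate. The key step joins them in one flask as a (4+3) annulation: B-alkyl Suzuki coupling at C4, then 7-exo dearomative reductive Heck cyclisation across the benzofuran C2=C3 bond. It exploits the peri relationship of C4 and C3 and the enol ether C2=C3 bond of a 2-arylbenzofuran, whose syn carbopalladation and hydride capture give the 2,3-trans dihydrofuran.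

Key step: step 9

Remark on labels and configuration: C2 (O-bearing) and C3 are the dihydrofuran carbons, C7 is the diarylmethine carbon of the seven-membered ring and C8 its CH2 group. With these labels the target is 2S,3S,7S (2,3-trans; C7 aryl cis to C3–H on the seven-membered ring). The antipode of the cobalt ligand in step 4 is the one that gives (S)-6.

**Fragment 1 (boronate)**

Step 1
Reactants: 1 2-bromo-4,6-dimethoxybenzaldehyde; 2 4-methoxyphenylmagnesium bromide
Product: 3 (2-bromo-4,6-dimethoxyphenyl)(4-methoxyphenyl)methanol (racemic)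
Conditions: THF, 0 °C; then aq. NH4Cl
Reagents that add atoms: none
Why: Grignard addition to the aldehyde; the aryl bromide does not exchange with an arylmagnesium halide at 0 °C, and the racemic carbinol centre is removed in step 2.

Step 2
Reactants: 3 (2-bromo-4,6-dimethoxyphenyl)(4-methoxyphenyl)methanol
Product: 4 (2-bromo-4,6-dimethoxyphenyl)(4-methoxyphenyl)methanone
Conditions: Dess–Martin periodinane, NaHCO3, CH2Cl2, 25 °C
Reagents that add atoms: none
Why: Dess–Martin oxidation of a secondary diaryl carbinol to the benzophenone; no other group is oxidisable.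

Step 3
Reactants: 4 (2-bromo-4,6-dimethoxyphenyl)(4-methoxyphenyl)methanone
Product: 5 1-bromo-3,5-dimethoxy-2-[1-(4-methoxyphenyl)ethenyl]benzene
Conditions: Ph3PCH3Br, KOtBu, toluene, 110 °C
Reagents that add atoms: methyltriphenylphosphonium bromide, C[P+](c1ccccc1)(c1ccccc1)c1ccccc1.[Br-]
Why: Wittig methylenation of a non-enolisable diaryl ketone; heating should overcome the hindrance of the 2,6-disubstituted ring.

Step 4
Reactants: 5 1-bromo-3,5-dimethoxy-2-[1-(4-methoxyphenyl)ethenyl]benzene
Product: 6 2-[(2S)-2-(2-bromo-4,6-dimethoxyphenyl)-2-(4-methoxyphenyl)ethyl]-4,4,5,5-tetramethyl-1,3,2-dioxaborolane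
Conditions: CoCl2 (2.5 mol %), chiral tBu-iminopyridine-oxazoline ligand (3 mol %), NaBHEt3 (7.5 mol %), HBpin, THF, 25 °C
Reagents that add atoms: pinacolborane, B1OC(C)(C)C(C)(C)O1
Why: Cobalt hydride-catalysed anti-Markovnikov asymmetric hydroboration of a 1,1-disubstituted aryl alkene; the ligand should tell the twisted 2,6-disubstituted ring B from the coplanar anisyl ring and so set C7 as S.

**Fragment 2 (iodobenzofuran)**

Step 5
Reactants: 7 1-iodo-3,5-dimethoxybenzene
Product: 8 2-iodo-4,6-dimethoxybenzaldehyde
Conditions: POCl3, DMF, 0 to 80 °C; then aq. NaOAc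
Reagents that add atoms: N,N-dimethylformamide, CN(C)C=O; water, O
Why: Vilsmeier–Haack formylation should go para to one methoxy group and ortho to the other (next to iodine), not at the crowded position between the two methoxy groups.

Step 6
Reactants: 8 2-iodo-4,6-dimethoxybenzaldehyde
Product: 9 2-hydroxy-6-iodo-4-methoxybenzaldehyde
Conditions: BCl3, CH2Cl2, −78 to 0 °C; then H2O
Reagents that add atoms: none
Why: Chelation-controlled ether cleavage: BCl3 bound to the aldehyde oxygen cleaves only the ortho methoxy group.

Step 7
Reactants: 9 2-hydroxy-6-iodo-4-methoxybenzaldehyde; 10 diethyl (4-methoxybenzyl)phosphonate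
Product: 11 3-iodo-5-methoxy-2-[(E)-2-(4-methoxyphenyl)ethenyl]phenol
Conditions: KOtBu (2.5 equiv), DMF, 0 to 25 °C; then aq. HCl
Reagents that add atoms: none
Why: Horner–Wadsworth–Emmons olefination with a benzyl phosphonate should give the E-stilbene; the extra base covers the phenol.

Step 8
Reactants: 11 3-iodo-5-methoxy-2-[(E)-2-(4-methoxyphenyl)ethenyl]phenol
Product: 13 4-iodo-6-methoxy-2-(4-methoxyphenyl)-1-benzofuran, via trans-3,4-diiodo-2,3-dihydrobenzofuran 12 (not isolated)
Conditions: I2, K2CO3, THF, 25 °C; then aq. Na2S2O3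
Reagents that add atoms: none
Why: Iodine-mediated oxidative cyclisation of a 2-hydroxystilbene: iodonium formation, attack of the phenoxide at the anisyl-bearing carbon, then base-induced loss of HI to the aromatic benzofuran.

**Union and end game**

Step 9
Reactants: 6 2-[(2S)-2-(2-bromo-4,6-dimethoxyphenyl)-2-(4-methoxyphenyl)ethyl]-4,4,5,5-tetramethyl-1,3,2-dioxaborolane; 13 4-iodo-6-methoxy-2-(4-methoxyphenyl)-1-benzofuran
Product: 15 (2S,3S,7S)-penta-O-methylampelopsin B, via open-chain bromo benzofuran 14 (not isolated)
Conditions: PdCl2(dppf) (10 mol %), Cs2CO3, DMF/H2O 10:1, 60 °C; then HCO2Na, 100 °C, same flask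
Reagents that add atoms: none
Why: Proposed new method: zerovalent palladium inserts first into the C–I bond of 13, the base-activated primary boronate 6 transmetalates and reductive elimination forms the C8–C4 bond (14); the same catalyst then inserts into the aryl C–Br bond, syn carbopalladation of the benzofuran C2=C3 bond forms the ring B–C3 bond, and the benzylic C2–palladium species, which has no syn β-hydrogen, is reduced by formate (decarboxylation, then C–H reductive elimination with retention). The closest known reaction types are the B-alkyl Suzuki–Miyaura coupling and the intramolecular dearomative reductive Heck reaction of indoles and benzofurans; new is their merger in one flask as a (4+3) annulation and the seven-membered closure from the peri position C4. The seven-membered ring closes by 7-exo-trig carbopalladation, while the dihydrofuran arises by dearomatisation and not by ring closure. C2 and C3 should come out trans because aryl and palladium add to the same face and hydride replaces palladium with retention; C3 is set relative to C7 by a boat-like transition state in which ring A and C8 lie on one face of ring B, C7–H eclipses the ring B plane next to the methoxy group (allylic 1,3-strain) and the anisyl group sits on the convex face, which puts C3–H cis to the C7 aryl group as in the target. The step needs C–I to react before C–Br, which the faster oxidative addition of the iodide and the hindered position of the bromide should secure, and it needs carbopalladation to outrun formate reduction of the arylpalladium bromide and C–H arylation of the anisyl ring, which late addition of formate and the electron-rich enol ether bond held close by the tether should secure.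

Step 10
Reactants: 15 (2S,3S,7S)-penta-O-methylampelopsin B
Product: 16 ampelopsin B
Conditions: BBr3 (10 equiv), CH2Cl2, −78 to 25 °C; then H2O/MeOH
Reagents that add atoms: none
Why: Lewis acid cleavage of all five aryl methyl ethers with BBr3; no stereocentre carries an acidic hydrogen, and the 2,3-trans dihydrofuran is the stable isomer should the benzylic C2–O bond open reversibly.

**Compound list**

1 | 2-bromo-4,6-dimethoxybenzaldehyde | O=Cc1c(Br)cc(OC)cc1OC | starting material
2 | 4-methoxyphenylmagnesium bromide | COc1ccc([Mg]Br)cc1 | starting material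
3 | (2-bromo-4,6-dimethoxyphenyl)(4-methoxyphenyl)methanol, racemic | COc1ccc(C(O)c2c(Br)cc(OC)cc2OC)cc1 | intermediate
4 | (2-bromo-4,6-dimethoxyphenyl)(4-methoxyphenyl)methanone | COc1ccc(C(=O)c2c(Br)cc(OC)cc2OC)cc1 | intermediate
5 | 1-bromo-3,5-dimethoxy-2-[1-(4-methoxyphenyl)ethenyl]benzene | COc1ccc(C(=C)c2c(Br)cc(OC)cc2OC)cc1 | intermediate
6 | 2-[(2S)-2-(2-bromo-4,6-dimethoxyphenyl)-2-(4-methoxyphenyl)ethyl]-4,4,5,5-tetramethyl-1,3,2-dioxaborolane | COc1ccc([C@H](CB2OC(C)(C)C(C)(C)O2)c2c(Br)cc(OC)cc2OC)cc1 | intermediate
7 | 1-iodo-3,5-dimethoxybenzene | COc1cc(I)cc(OC)c1 | starting material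
8 | 2-iodo-4,6-dimethoxybenzaldehyde | O=Cc1c(I)cc(OC)cc1OC | intermediate
9 | 2-hydroxy-6-iodo-4-methoxybenzaldehyde | O=Cc1c(I)cc(OC)cc1O | intermediate
10 | diethyl (4-methoxybenzyl)phosphonate | CCOP(=O)(Cc1ccc(OC)cc1)OCC | starting material
11 | 3-iodo-5-methoxy-2-[(E)-2-(4-methoxyphenyl)ethenyl]phenol | COc1ccc(/C=C/c2c(O)cc(OC)cc2I)cc1 | intermediate
12 | trans-3,4-diiodo-6-methoxy-2-(4-methoxyphenyl)-2,3-dihydro-1-benzofuran, racemic, relative configuration shown | COc1ccc([C@@H]2Oc3cc(OC)cc(I)c3[C@H]2I)cc1 | intermediate
13 | 4-iodo-6-methoxy-2-(4-methoxyphenyl)-1-benzofuran | COc1ccc(-c2cc3c(I)cc(OC)cc3o2)cc1 | intermediate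
14 | 4-[(2S)-2-(2-bromo-4,6-dimethoxyphenyl)-2-(4-methoxyphenyl)ethyl]-6-methoxy-2-(4-methoxyphenyl)-1-benzofuran | COc1ccc([C@H](Cc2cc(OC)cc3oc(-c4ccc(OC)cc4)cc23)c2c(Br)cc(OC)cc2OC)cc1 | intermediate
15 | (2S,3S,7S)-penta-O-methylampelopsin B (2,3-trans dihydrobenzofuran fused through C3 and C4 to the dibenzo seven-membered ring; C7 anisyl cis to C3–H) | COc1ccc([C@@H]2Cc3cc(OC)cc4c3[C@H](c3cc(OC)cc(OC)c32)[C@@H](c2ccc(OC)cc2)O4)cc1 | intermediate
16 | ampelopsin B | Oc1ccc([C@@H]2Cc3cc(O)cc4c3[C@H](c3cc(O)cc(O)c32)[C@@H](c2ccc(O)cc2)O4)cc1 | target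

**Step count.** Total: 10 steps. Longest linear sequence: 6 steps (steps 1–4, 9, 10 or steps 5–8, 9, 10).

**Steps most likely to fail**

1. Step 9. The arylpalladium intermediates may be reduced by formate before they couple or cyclise. The arylpalladium bromide may instead arylate a C–H bond of the anisyl ring. Base may rearomatise the carbopalladation product instead of formate reducing it. Facial selectivity at C3 may be poor. Fallback, from 6 and 13 and back at 15: the Suzuki coupling is run alone (PdCl2(dppf), Cs2CO3, DMF/H2O, 60 °C) and 14 is isolated. Intramolecular direct arylation at C3 (Pd(OAc)2, PCy3·HBF4, K2CO3, DMA, 130 °C) then gives the fully aromatic benzofuran-fused dibenzocycloheptene F1. Ionic hydrogenation of F1 (Et3SiH, CF3CO2H, CH2Cl2) protonates C3 and delivers hydride to the C2 oxocarbenium ion; under the acid, C2 can equilibrate to the trans isomer by reversible opening of the benzylic C2–O bond, which leads to 15.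

2. Step 4. The hindered diaryl alkene may insert slowly, the two aryl groups may be told apart poorly (low enantioselectivity), or low-valent cobalt may attack the aryl bromide. Fallback, from 1 and back at 6: Horner–Wadsworth–Emmons reaction of 1 with triethyl phosphonoacetate (NaH, THF) gives ethyl (E)-3-(2-bromo-4,6-dimethoxyphenyl)prop-2-enoate F2. Asymmetric conjugate addition of 4-methoxyphenylboronic acid (Rh(acac)(C2H4)2, BINAP antipode that gives S, dioxane/H2O, 100 °C) gives ethyl (3S)-3-(2-bromo-4,6-dimethoxyphenyl)-3-(4-methoxyphenyl)propanoate F3. LiOH gives the acid F4, and N-hydroxyphthalimide with diisopropylcarbodiimide gives the redox-active ester F5. Decarboxylative borylation (B2pin2, Cu(acac)2, LiOH·H2O, MgCl2) replaces the carboxyl carbon by boron and gives 6 with C7 untouched.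

3. Step 8. Iodine may iodinate the electron-rich phenol ring in competition with cyclisation, or loss of HI from 12 may stall; the olefination of the free phenol aldehyde in step 7 may also be sluggish. Fallback, from 9 and back at 13: NaBH4 (MeOH, 0 °C) gives 2-(hydroxymethyl)-3-iodo-5-methoxyphenol F6. PPh3·HBr (MeCN, reflux) gives (2-hydroxy-6-iodo-4-methoxybenzyl)triphenylphosphonium bromide F7. 4-Methoxybenzoyl chloride and Et3N (toluene, reflux) acylate the phenol and close the furan by intramolecular Wittig reaction to 13.

**Further compounds**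

F1 | step 9 | (7S)-2,3-didehydro-penta-O-methylampelopsin B (benzofuran analogue of 15) | COc1ccc([C@@H]2Cc3cc(OC)cc4oc(-c5ccc(OC)cc5)c(-c5cc(OC)cc(OC)c52)c34)cc1
F2 | step 4 | ethyl (E)-3-(2-bromo-4,6-dimethoxyphenyl)prop-2-enoate | CCOC(=O)/C=C/c1c(Br)cc(OC)cc1OC
F3 | step 4 | ethyl (3S)-3-(2-bromo-4,6-dimethoxyphenyl)-3-(4-methoxyphenyl)propanoate | COc1ccc([C@H](CC(=O)OCC)c2c(Br)cc(OC)cc2OC)cc1
F4 | step 4 | (3S)-3-(2-bromo-4,6-dimethoxyphenyl)-3-(4-methoxyphenyl)propanoic acid | COc1ccc([C@H](CC(=O)O)c2c(Br)cc(OC)cc2OC)cc1
F5 | step 4 | 1,3-dioxoisoindolin-2-yl (3S)-3-(2-bromo-4,6-dimethoxyphenyl)-3-(4-methoxyphenyl)propanoate | COc1ccc([C@H](CC(=O)ON2C(=O)c3ccccc3C2=O)c2c(Br)cc(OC)cc2OC)cc1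
F6 | step 8 | 2-(hydroxymethyl)-3-iodo-5-methoxyphenol | OCc1c(O)cc(OC)cc1I
F7 | step 8 | (2-hydroxy-6-iodo-4-methoxybenzyl)triphenylphosphonium bromide | COc1cc(O)c(C[P+](c2ccccc2)(c2ccccc2)c2ccccc2)c(I)c1.[Br-]
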